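**Strategy.** Ring A (C1–C5 and C10, labdane numbering) is a cyclohexane fused to ring B along C5–C10, with a quaternary C10 and the C4 gem-dimethyl group next to C5: the retron of a [4+2] cycloaddition. An enantioselective Diels–Alder reaction between 2,6-dimethyl-1,4-benzoquinone (future ring B; its C5=C10 bond is the dienophile) and 4-methylpenta-1,3-diene (C1–C4) forms C1–C10 and C4–C5 in one operation and sets C10. The quinone carbonyls then serve in turn: C6 is erased via its enol triflate with trans-selective hydrogenation at C5, and C9 becomes the enol triflate that takes the C11–C15 chain by Negishi coupling. (S)-Glycidol delivers the glyceride.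

Key step: step 1

Remark on numbering: ring and chain atoms are referred to by labdane numbers (ring A = C1–C5, C10; ring B = C5–C10; chain C11–C15); the decalin of the target is (5R,10R), the mirror image of the common labdane series.

Assumption: the catalyst enantiomer written in step 1 is the working choice from the usual carbonyl-coordination model for this catalyst class; if that model assigns the opposite quinone face, the mirror-image catalyst is used so that C10 is R.

**Step 1**
Reactants: 1 2,6-dimethyl-1,4-benzoquinone; 2 4-methylpenta-1,3-diene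
Product: 3 (4aS,8aR)-2,5,5,8a-tetramethyl-4a,5,8,8a-tetrahydronaphthalene-1,4-dione (cis-fused ene-dione)
Conditions: (S)-3,3-diphenyl-1-(2-methylphenyl)tetrahydro-1H,3H-pyrrolo[1,2-c][1,3,2]oxazaborole (20 mol %), Tf2NH (16 mol %), 2 (5 equiv, slow addition), CH2Cl2, −78 → −20 °C
Reagents that add atoms: none
Why: Catalytic enantioselective Diels–Alder reaction of a quinone under oxazaborolidinium-cation catalysis, a concerted but asynchronous [4+2] cycloaddition in which the diene CH2 terminus (C1) bonds in advance to the methyl-bearing β-carbon (C10) and the Me2C terminus (C4) closes onto the α-CH (C5). Ring A is closed by intermolecular suprafacial [4π+2π] addition across the C5=C10 bond of ring B, leaving a C2=C3 double bond. The quaternary C10 centre is set by the catalyst, which binds the more basic and unhindered C6 carbonyl (flanked by two CH groups) and shields one face of the adjacent C5=C10 bond; C5 forms cis to the C10 methyl by suprafacial addition and is reset in step 3. The regioselectivity needed (C4 to C5, not to C10) is secured electronically, because activation through C6=O makes C10 the electrophilic β-carbon for the nucleophilic CH2 end, and sterically, because the other orientation would join two quaternary carbons. Site selectivity does not arise, since the two ring double bonds of 1 are homotopic. The diene is slowed by its (Z)-methyl group, so it is used in excess and added slowly to limit acid-induced oligomerisation.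

**Step 2**
Reactants: 3 (4aS,8aR)-2,5,5,8a-tetramethyl-4a,5,8,8a-tetrahydronaphthalene-1,4-dione
Product: 5 (8aR)-2,5,5,8a-tetramethyl-1-oxo-1,5,8,8a-tetrahydronaphthalen-4-yl trifluoromethanesulfonate, via potassium dienolate 4 (not isolated)
Conditions: KN(SiMe3)2 (1.1 equiv), THF, −78 °C; then PhNTf2, −78 → 0 °C
Reagents that add atoms: N-phenylbis(trifluoromethanesulfonimide), O=S(=O)(N(c1ccccc1)S(=O)(=O)C(F)(F)F)C(F)(F)F
Why: Kinetic deprotonation and O-sulfonylation (enol triflate formation): the C6 carbonyl has a single α-hydrogen (H5; C7 is vinylic) and the C9 carbonyl has none, so the enolate forms towards C5, which deliberately erases the cis C5 centre and turns the C6 oxygen into a leaving group.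

**Step 3**
Reactants: 5 (8aR)-2,5,5,8a-tetramethyl-1-oxo-1,5,8,8a-tetrahydronaphthalen-4-yl trifluoromethanesulfonate
Product: 6 (4aR,8aR)-2,5,5,8a-tetramethyloctahydronaphthalen-1(2H)-one (trans-fused; C2 epimers)
Conditions: H2 (3 atm), PtO2 (10 mol %), NaHCO3, EtOAc, rt
Reagents that add atoms: none
Why: Heterogeneous hydrogenation with hydrogenolysis of the enol triflate C–O bond over PtO2 (enol triflate to alkane, a known ketone-to-methylene tactic) should saturate C2=C3, C7=C8 and C5=C6 and remove the C6 oxygen; hydrogen reaches C5 from the face opposite the axial C10 methyl and the syn C4 methyl, as in the hydrogenation of 4,4-dimethyl-Δ5-steroids to 5α products, which gives the trans fusion (C5 R), while the C9 ketone flanked by quaternary C10 should resist reduction in neutral solvent.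

**Step 4**
Reactants: 6 (4aR,8aR)-2,5,5,8a-tetramethyloctahydronaphthalen-1(2H)-one
Product: 8 (4aR,8aR)-2,5,5,8a-tetramethyl-3,4,4a,5,6,7,8,8a-octahydronaphthalen-1-yl trifluoromethanesulfonate, via potassium enolate 7 (not isolated)
Conditions: KN(SiMe3)2, THF, −78 → 0 °C; then PhNTf2, −78 °C → rt
Reagents that add atoms: N-phenylbis(trifluoromethanesulfonimide), O=S(=O)(N(c1ccccc1)S(=O)(=O)C(F)(F)F)C(F)(F)F
Why: Enol triflate formation: ketone 6 can enolise only towards C8 because C10 is quaternary, so the tetrasubstituted C8=C9 enol triflate forms regiospecifically and the C8 epimers converge.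

**Step 5**
Reactants: 9 (3R)-5-methoxy-3-methyl-5-oxopentanoic acid [(R)-methyl hydrogen 3-methylglutarate]
Product: 10 methyl (3R)-5-hydroxy-3-methylpentanoate
Conditions: BH3·SMe2, THF, −10 °C → rt; then MeOH
Reagents that add atoms: none
Why: Chemoselective borane reduction of a carboxylic acid beside a methyl ester; the stereocentre is not touched.

**Step 6**
Reactants: 10 methyl (3R)-5-hydroxy-3-methylpentanoate
Product: 11 methyl (3S)-5-iodo-3-methylpentanoate
Conditions: I2, PPh3, imidazole, CH2Cl2, 0 °C → rt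
Reagents that add atoms: iodine, II
Why: Appel-type iodination of the primary alcohol by SN2 displacement remote from the stereocentre, whose descriptor changes only through the CIP priorities.

**Step 7**
Reactants: 8 (4aR,8aR)-2,5,5,8a-tetramethyl-3,4,4a,5,6,7,8,8a-octahydronaphthalen-1-yl trifluoromethanesulfonate; 11 methyl (3S)-5-iodo-3-methylpentanoate
Product: 13 methyl (3R)-3-methyl-5-[(4aR,8aR)-2,5,5,8a-tetramethyl-3,4,4a,5,6,7,8,8a-octahydronaphthalen-1-yl]pentanoate, via alkylzinc iodide 12 (not isolated)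
Conditions: 11, Zn dust (activated), LiCl, THF, 40 °C; then 8, Pd(OAc)2 (5 mol %), SPhos (10 mol %), THF/NMP, 50 °C
Reagents that add atoms: none
Why: Ester-tolerant zinc insertion into the primary iodide followed by Negishi sp2–sp3 cross-coupling (divalent palladium acetate reduced in the flask to the active zerovalent palladium–phosphine catalyst) forms C9–C11 and fixes the C8=C9 double bond, as established for hindered 2,6,6-trisubstituted cyclohexenyl triflates; no stereocentre is formed or touched.

**Step 8**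
Reactants: 13 methyl (3R)-3-methyl-5-[(4aR,8aR)-2,5,5,8a-tetramethyl-3,4,4a,5,6,7,8,8a-octahydronaphthalen-1-yl]pentanoate
Product: 14 (3R)-3-methyl-5-[(4aR,8aR)-2,5,5,8a-tetramethyl-3,4,4a,5,6,7,8,8a-octahydronaphthalen-1-yl]pentanoic acid
Conditions: LiOH·H2O, THF/MeOH/H2O, rt; then 1 M HCl
Reagents that add atoms: lithium hydroxide (hydroxide oxygen), [Li+].[OH-]
Why: Saponification of the methyl ester, which affects neither the tetrasubstituted alkene nor the β-stereocentre.

**Step 9**
Reactants: 14 (3R)-3-methyl-5-[(4aR,8aR)-2,5,5,8a-tetramethyl-3,4,4a,5,6,7,8,8a-octahydronaphthalen-1-yl]pentanoic acid; 15 (S)-glycidol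
Product: 16 [(2R)-oxiran-2-yl]methyl (3R)-3-methyl-5-[(4aR,8aR)-2,5,5,8a-tetramethyl-3,4,4a,5,6,7,8,8a-octahydronaphthalen-1-yl]pentanoate
Conditions: DCC, DMAP (10 mol %), CH2Cl2, 0 °C → rt
Reagents that add atoms: none
Why: Steglich esterification at the primary hydroxyl of glycidol; the epoxide and its stereocentre are not involved, and the descriptor becomes R only through the CIP priorities.

**Step 10**
Reactants: 16 [(2R)-oxiran-2-yl]methyl (3R)-3-methyl-5-[(4aR,8aR)-2,5,5,8a-tetramethyl-3,4,4a,5,6,7,8,8a-octahydronaphthalen-1-yl]pentanoate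
Product: 17 (2R)-3-acetoxy-2-hydroxypropyl (3R)-3-methyl-5-[(4aR,8aR)-2,5,5,8a-tetramethyl-3,4,4a,5,6,7,8,8a-octahydronaphthalen-1-yl]pentanoate (CNP0137802.3)
Conditions: AcOH (3 equiv), Et4NBr (5 mol %), toluene, 80 °C
Reagents that add atoms: acetic acid, CC(=O)O
Why: Halide-catalysed addition of a carboxylic acid to a terminal epoxide: acetate attacks the unsubstituted epoxide carbon (SN2), so the glycerol C2 centre is retained and the secondary hydroxyl is set free between the two primary esters.

**Compound list**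
1 | 2,6-dimethyl-1,4-benzoquinone | CC1=CC(=O)C=C(C)C1=O | starting material
2 | 4-methylpenta-1,3-diene | CC(C)=CC=C | starting material
3 | (4aS,8aR)-2,5,5,8a-tetramethyl-4a,5,8,8a-tetrahydronaphthalene-1,4-dione | O=C1C(C)=CC(=O)[C@H]2C(C)(C)C=CC[C@@]12C | intermediate
4 | potassium (8aR)-2,5,5,8a-tetramethyl-1-oxo-1,5,8,8a-tetrahydronaphthalen-4-olate (not isolated) | O=C1C(C)=CC([O-])=C2C(C)(C)C=CC[C@@]12C.[K+] | intermediate
5 | (8aR)-2,5,5,8a-tetramethyl-1-oxo-1,5,8,8a-tetrahydronaphthalen-4-yl trifluoromethanesulfonate | O=C1C(C)=CC(OS(=O)(=O)C(F)(F)F)=C2C(C)(C)C=CC[C@@]12C | intermediate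
6 | (4aR,8aR)-2,5,5,8a-tetramethyloctahydronaphthalen-1(2H)-one (C2 epimers) | O=C1C(C)CC[C@@H]2C(C)(C)CCC[C@@]12C | intermediate
7 | potassium (4aR,8aR)-2,5,5,8a-tetramethyl-3,4,4a,5,6,7,8,8a-octahydronaphthalen-1-olate (not isolated) | [K+].[O-]C1=C(C)CC[C@@H]2C(C)(C)CCC[C@@]12C | intermediate
8 | (4aR,8aR)-2,5,5,8a-tetramethyl-3,4,4a,5,6,7,8,8a-octahydronaphthalen-1-yl trifluoromethanesulfonate | FC(F)(F)S(=O)(=O)OC1=C(C)CC[C@@H]2C(C)(C)CCC[C@@]12C | intermediate
9 | (3R)-5-methoxy-3-methyl-5-oxopentanoic acid | COC(=O)C[C@H](C)CC(O)=O | starting material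
10 | methyl (3R)-5-hydroxy-3-methylpentanoate | COC(=O)C[C@H](C)CCO | intermediate
11 | methyl (3S)-5-iodo-3-methylpentanoate | COC(=O)C[C@H](C)CCI | intermediate
12 | [(3S)-5-methoxy-3-methyl-5-oxopentyl]zinc iodide (not isolated) | COC(=O)C[C@H](C)CC[Zn]I | intermediate
13 | methyl (3R)-3-methyl-5-[(4aR,8aR)-2,5,5,8a-tetramethyl-3,4,4a,5,6,7,8,8a-octahydronaphthalen-1-yl]pentanoate | COC(=O)C[C@H](C)CCC1=C(C)CC[C@@H]2C(C)(C)CCC[C@@]12C | intermediate
14 | (3R)-3-methyl-5-[(4aR,8aR)-2,5,5,8a-tetramethyl-3,4,4a,5,6,7,8,8a-octahydronaphthalen-1-yl]pentanoic acid | OC(=O)C[C@H](C)CCC1=C(C)CC[C@@H]2C(C)(C)CCC[C@@]12C | intermediate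
15 | (S)-glycidol [(2S)-oxiran-2-ylmethanol] | OC[C@H]1CO1 | starting material
16 | [(2R)-oxiran-2-yl]methyl (3R)-3-methyl-5-[(4aR,8aR)-2,5,5,8a-tetramethyl-3,4,4a,5,6,7,8,8a-octahydronaphthalen-1-yl]pentanoate | O=C(C[C@H](C)CCC1=C(C)CC[C@@H]2C(C)(C)CCC[C@@]12C)OC[C@H]1CO1 | intermediate
17 | (2R)-3-acetoxy-2-hydroxypropyl (3R)-3-methyl-5-[(4aR,8aR)-2,5,5,8a-tetramethyl-3,4,4a,5,6,7,8,8a-octahydronaphthalen-1-yl]pentanoate | CC(=O)OC[C@@H](O)COC(=O)C[C@H](C)CCC1=C(C)CC[C@@H]2C(C)(C)CCC[C@@]12C | target

**Step count.** Total: 10 steps. Longest linear sequence: 8 steps (1, 2, 3, 4, 7, 8, 9, 10); steps 5 and 6 prepare the side chain.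

**Steps most likely to fail**

Step 1. The diene populates its s-cis form poorly because of the (Z)-methyl group, so the cycloaddition may be slow, the acidic catalyst may oligomerise the diene, and facial control may erode at the temperature needed. The fallback sets out from 1 and 2 and returns at 6. The two components are combined without any Lewis acid under high pressure (CH2Cl2, 12 kbar, 40 °C), which should give, with the same sterically dictated regiochemistry, the racemic adduct rac-(4aS,8aR)-2,5,5,8a-tetramethyl-4a,5,8,8a-tetrahydronaphthalene-1,4-dione F1. The conditions of steps 2 and 3 then convert F1 into the racemic dienone triflate rac-2,5,5,8a-tetramethyl-1-oxo-1,5,8,8a-tetrahydronaphthalen-4-yl trifluoromethanesulfonate F2 and the racemic trans-decalone rac-(4aR,8aR)-2,5,5,8a-tetramethyloctahydronaphthalen-1(2H)-one F3. F3 is resolved by addition of lithiated (S)-N,S-dimethyl-S-phenylsulfoximine (n-BuLi, THF, −78 °C) and chromatographic separation of the diastereomeric β-hydroxysulfoximines. Thermolysis (toluene, 110 °C) of the diastereomer derived from the (4aR,8aR)-ketone, (4aR,8aR)-2,5,5,8a-tetramethyl-1-{[(S)-N-methyl-S-phenylsulfonimidoyl]methyl}decahydronaphthalen-1-ol F4, should release 6.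

Step 3. Hydrogen may add to C5=C6 with poor facial selectivity (cis fusion), the C9 carbonyl may be over-reduced, or C–O hydrogenolysis may be incomplete. The fallback sets out from 5 and returns at 6; it separates the events and sets C5 by radical hydrogen-atom transfer.
- Conjugate reduction of the enone with [(Ph3P)CuH]6 (toluene, rt; aqueous NH4Cl) should give the β,γ-unsaturated ketone (8aR)-2,5,5,8a-tetramethyl-1-oxo-1,2,3,5,8,8a-hexahydronaphthalen-4-yl trifluoromethanesulfonate F5.
- Palladium-catalysed formate reduction of the enol triflate (Pd(OAc)2, PPh3, HCO2H, Bu3N, DMF, 60 °C) should give the C5=C6 olefin (8aR)-2,5,5,8a-tetramethyl-3,5,8,8a-tetrahydronaphthalen-1(2H)-one F6.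
- Mild hydrogenation (H2, 1 atm, Pd/C, EtOAc) should saturate only the ring A double bond to give (8aR)-2,5,5,8a-tetramethyl-3,5,6,7,8,8a-hexahydronaphthalen-1(2H)-one F7.
- Hydrogen-atom-transfer hydrogenation (Mn(dpm)3, PhSiH3, t-BuOOH, i-PrOH, rt) then reduces the tertiary C5 radical from the face anti to the C10 methyl and gives 6.

Step 2. Deprotonation of the hindered H5 may be incomplete, or the C8 methyl may be deprotonated in its place (vinylogous enolisation), giving a regioisomeric enol triflate. The fallback sets out from 3 and returns at 6; it replaces enolate chemistry by reduction and elimination.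
- Luche reduction of the less hindered C6 carbonyl (NaBH4, CeCl3·7H2O, MeOH, −78 °C) should give the allylic alcohol (4R,4aS,8aR)-4-hydroxy-2,5,5,8a-tetramethyl-4a,5,8,8a-tetrahydronaphthalen-1(4H)-one F8, drawn for the expected hydride attack on the face of H5.
- Mesylation (MsCl, Et3N, CH2Cl2, 0 °C) should give (4R,4aS,8aR)-2,5,5,8a-tetramethyl-1-oxo-1,4,4a,5,8,8a-hexahydronaphthalen-4-yl methanesulfonate F9.
- Anti elimination of H5 (DBU, toluene, 80 °C) should give the dienone (8aR)-2,5,5,8a-tetramethyl-8,8a-dihydronaphthalen-1(5H)-one F10, which is hydrogenated under the conditions of step 3 to 6.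

**Further compounds**
F1 | step 1 | rac-(4aS,8aR)-2,5,5,8a-tetramethyl-4a,5,8,8a-tetrahydronaphthalene-1,4-dione (racemate, one enantiomer drawn) | O=C1C(C)=CC(=O)[C@H]2C(C)(C)C=CC[C@@]12C
F2 | step 1 | rac-2,5,5,8a-tetramethyl-1-oxo-1,5,8,8a-tetrahydronaphthalen-4-yl trifluoromethanesulfonate (racemate) | O=C1C(C)=CC(OS(=O)(=O)C(F)(F)F)=C2C(C)(C)C=CCC12C
F3 | step 1 | rac-(4aR,8aR)-2,5,5,8a-tetramethyloctahydronaphthalen-1(2H)-one (racemate, one enantiomer drawn) | O=C1C(C)CC[C@@H]2C(C)(C)CCC[C@@]12C
F4 | step 1 | (4aR,8aR)-2,5,5,8a-tetramethyl-1-{[(S)-N-methyl-S-phenylsulfonimidoyl]methyl}decahydronaphthalen-1-ol (1-hydroxyl cis to the 8a-methyl, 2-methyl equatorial, as expected) | O[C@]1(C[S@@](=O)(=NC)c3ccccc3)[C@@H](C)CC[C@@H]2C(C)(C)CCC[C@@]12C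
F5 | step 3 | (8aR)-2,5,5,8a-tetramethyl-1-oxo-1,2,3,5,8,8a-hexahydronaphthalen-4-yl trifluoromethanesulfonate (C2 epimers) | O=C1C(C)CC(OS(=O)(=O)C(F)(F)F)=C2C(C)(C)C=CC[C@@]12C
F6 | step 3 | (8aR)-2,5,5,8a-tetramethyl-3,5,8,8a-tetrahydronaphthalen-1(2H)-one (C2 epimers) | O=C1C(C)CC=C2C(C)(C)C=CC[C@@]12C
F7 | step 3 | (8aR)-2,5,5,8a-tetramethyl-3,5,6,7,8,8a-hexahydronaphthalen-1(2H)-one (C2 epimers) | O=C1C(C)CC=C2C(C)(C)CCC[C@@]12C
F8 | step 2 | (4R,4aS,8aR)-4-hydroxy-2,5,5,8a-tetramethyl-4a,5,8,8a-tetrahydronaphthalen-1(4H)-one | O=C1C(C)=C[C@@H](O)[C@H]2C(C)(C)C=CC[C@@]12C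
F9 | step 2 | (4R,4aS,8aR)-2,5,5,8a-tetramethyl-1-oxo-1,4,4a,5,8,8a-hexahydronaphthalen-4-yl methanesulfonate | O=C1C(C)=C[C@@H](OS(C)(=O)=O)[C@H]2C(C)(C)C=CC[C@@]12C
F10 | step 2 | (8aR)-2,5,5,8a-tetramethyl-8,8a-dihydronaphthalen-1(5H)-one | O=C1C(C)=CC=C2C(C)(C)C=CC[C@@]12C
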